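**Strategy.** Everything rests on cutting the cyclohexanone ring (C1, C10–C14) at C13–C14 and C1–C10. The C12 ketone flanked by the C11 methyl is read as a 2-silyloxy diene (C10=C11–C12=C13). The C14 butyrate next to quaternary C1 is read as a (Z)-β-butanoyloxy methacrolein whose formyl carbon is C2. A Diels–Alder reaction, tethered through an aluminium alkoxide of the tertiary C8 hydroxyl, unites the fully elaborated lactone diene (C3–C13, from D-erythrulose) with this dienophile. It closes the six-membered ring and sets C1, C10 and C14, with C11 held latent in the enol ether. A Nozaki–Hiyama–Kishi reaction at C2–C3 then closes the ten-membered ring.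

Key step: step 17

Remark on the chemistry: atom labels follow the briarane skeleton (C15 = methyl on C1, C16 = methylene on C5, C18 = methyl on C17, C19 = lactone carbonyl, C20 = methyl on C11); compounds 1, 14, 19 and 23 are assumed purchasable; every stereocentre of an intermediate has the spatial arrangement of the target except C6, which is carried as the inverted oxygenated centre until the last step, and the SMILES in the list are authoritative.

Step 1
Reactants: 1 D-erythrulose
Product: 2 3,4-O-isopropylidene-D-erythrulose
Conditions: 2,2-dimethoxypropane, camphorsulfonic acid (cat.), acetone, 23 °C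
Reagents that add atoms: 2,2-dimethoxypropane, COC(C)(C)OC
Why: Acid-catalysed transacetalisation (acetonide protection) closes the five-membered dioxolane on the vicinal C9/C10 diol and leaves the C7 hydroxyl of the α-ketol free.

Step 2
Reactants: 2 3,4-O-isopropylidene-D-erythrulose
Product: 3 1-O-triethylsilyl ether of 2
Conditions: Et3SiCl, imidazole, CH2Cl2, 0 °C
Reagents that add atoms: chlorotriethylsilane, CC[Si](Cl)(CC)CC
Why: Standard silylation of the only free hydroxyl, with a triethylsilyl group that can later be removed beside a tert-butyldimethylsilyl ether.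

Step 3
Reactants: 4 acrolein
Product: 6 2-bromoacrolein, via 2,3-dibromopropanal 5 (not isolated)
Conditions: Br2, CH2Cl2, −78 °C; then Et3N, −78 → 0 °C
Reagents that add atoms: bromine, BrBr
Why: Bromine adds to the enal and triethylamine then removes the acidic α-hydrogen with loss of the β-bromide (bromination–dehydrobromination), the usual preparation of this aldehyde.

Step 4
Reactants: 3 1-O-triethylsilyl ether of 2; 6 2-bromoacrolein
Product: 8 syn,syn-aldol (C6–OH, C7–OSiEt3), via dicyclohexylboron Z-enolate 7 (not isolated)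
Conditions: (c-C6H11)2BCl, Et3N, Et2O, −78 → 0 °C; then 6, −78 °C; then pH 7 buffer, MeOH, H2O2, 0 °C
Reagents that add atoms: none
Why: Boron aldol reaction in which enolisation toward the CH2OSi side gives the Z enolate, its chair transition state gives the 6,7-syn aldol, and the aldehyde adds to the enolate face anti to the dioxolane C–O bond so that the C7 oxygen comes out syn to the C9 oxygen (substrate control known for protected erythrulose ketones), C6 being formed on purpose with the arrangement that the final chloride displacement inverts.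

Step 5
Reactants: 8 syn,syn-aldol
Product: 9 C6 tert-butyldimethylsilyl ether of 8
Conditions: t-BuMe2SiOTf, 2,6-lutidine, CH2Cl2, −78 °C
Reagents that add atoms: tert-butyldimethylsilyl triflate, CC(C)(C)[Si](C)(C)OS(=O)(=O)C(F)(F)F
Why: A silyl triflate with a hindered base silylates the β-hydroxy ketone at low temperature without retro-aldol cleavage.

Step 6
Reactants: 9 C6 tert-butyldimethylsilyl ether of 8
Product: 10 α-hydroxy ketone (C7–OH free)
Conditions: HF·pyridine, pyridine, THF, 0 °C
Reagents that add atoms: none
Why: Buffered HF cleaves the more labile triethylsilyl ether selectively while the tert-butyldimethylsilyl ether and the acetonide stay (selective desilylation).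

Step 7
Reactants: 10 α-hydroxy ketone; 11 2-bromopropanoyl bromide
Product: 12 C7 2-bromopropanoate of 10
Conditions: pyridine, CH2Cl2, −20 °C
Reagents that add atoms: none
Why: Acylation of the secondary α-ketol hydroxyl by an acid bromide, the configuration at the bromine-bearing carbon being irrelevant because that carbon becomes an enolate in the next step.

Step 8
Reactants: 12 C7 2-bromopropanoate of 10
Product: 13 hydroxy lactone (C8–OH, C17 methyl)
Conditions: SmI2 (2.2 equiv), THF, −78 °C; aq NH4Cl
Reagents that add atoms: none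
Why: SmI2 reduces the α-bromo ester to a samarium enolate that adds to the neighbouring ketone (intramolecular Reformatsky reaction, 5-exo), the bulky dioxolanyl group on C8 taking the ring face opposite the C6 side chain so that the C8 hydroxyl is cis to C6, and the C17 methyl settling trans to the C9 arm, the less crowded arrangement of this epimerisable centre.

Step 9
Reactants: 13 hydroxy lactone; 14 (E)-1,2-bis(tributylstannyl)ethene
Product: 15 (E)-dienylstannane
Conditions: Pd2(dba)3 (5 mol %), tri(2-furyl)phosphine, 14 (3 equiv), DMF, 60 °C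
Reagents that add atoms: none
Why: Stille coupling of the 2-bromoalkene with an excess of the distannane transfers one (E)-stannylvinyl group with retention and keeps the second tin for the next step.

Step 10
Reactants: 15 (E)-dienylstannane
Product: 16 (E)-dienyl iodide
Conditions: I2, CH2Cl2, 0 °C
Reagents that add atoms: iodine, II
Why: Iododestannylation replaces tin by iodine with retention of the E geometry of C3=C4.

Step 11
Reactants: 16 (E)-dienyl iodide
Product: 17 triol (C8, C9, C10 hydroxyls)
Conditions: AcOH/THF/H2O (3:1:1), 40 °C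
Reagents that add atoms: none
Why: Mild aqueous acid hydrolyses the terminal acetonide while the hindered secondary silyl ether and the lactone are kept.

Step 12
Reactants: 17 triol
Product: 18 α-hydroxy aldehyde (C10 aldehyde)
Conditions: TEMPO (0.1 equiv), N-chlorosuccinimide, Bu4NCl, CH2Cl2/aq NaHCO3–K2CO3 (pH 8.6), 0 °C
Reagents that add atoms: none
Why: Oxoammonium (TEMPO) oxidation with N-chlorosuccinimide as terminal oxidant is selective for the primary hydroxyl over the secondary and tertiary ones and does not cleave the glycol.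

Step 13
Reactants: 18 α-hydroxy aldehyde; 19 3-(triphenyl-λ5-phosphanylidene)butan-2-one
Product: 20 (E)-enone
Conditions: CH2Cl2, 40 °C
Reagents that add atoms: none
Why: Wittig reaction of the stabilised ylide gives the E trisubstituted enone (C9 trans to C12) under nearly neutral conditions that spare the α-hydroxy aldehyde from epimerisation.

Step 14
Reactants: 20 (E)-enone
Product: 21 C9 acetate of 20
Conditions: Ac2O, pyridine, DMAP (cat.), CH2Cl2, 0 °C
Reagents that add atoms: acetic anhydride, CC(=O)OC(C)=O
Why: Acetylation of the secondary allylic C9 hydroxyl installs the C9 acetate of the target, the hindered tertiary C8 hydroxyl staying free for the tether.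

Step 15
Reactants: 21 C9 acetate of 20
Product: 22 2-silyloxy diene
Conditions: i-Pr3SiOTf, Et3N, CH2Cl2, −78 → 0 °C
Reagents that add atoms: triisopropylsilyl triflate, CC(C)[Si](C(C)C)(C(C)C)OS(=O)(=O)C(F)(F)F
Why: Soft enolisation of the methyl ketone with silyl triflate and triethylamine gives the cross-conjugated 2-silyloxy diene, the bulky silyl triflate leaving the hindered tertiary alcohol unsilylated and the far less acidic lactone untouched.

Step 16
Reactants: 23 2-methylmalonaldehyde
Product: 25 (Z)-3-(butanoyloxy)-2-methylprop-2-enal, via lithium Z-enolate 24 (not isolated)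
Conditions: LiN(SiMe3)2, THF, −78 °C; then butanoyl chloride, −78 °C
Reagents that add atoms: butanoyl chloride, CCCC(Cl)=O
Why: The lithium enolate of the 1,3-dialdehyde is a U-shaped chelate whose O-acylation gives the enol ester with the acyloxy group cis to the formyl group, by analogy with the Z-selective enol sulfonate formation from lithium chelates of 1,3-dicarbonyl compounds.

Step 17
Reactants: 22 2-silyloxy diene; 25 (Z)-3-(butanoyloxy)-2-methylprop-2-enal
Product: 27 cycloadduct (cyclohexene aldehyde), via dimethylaluminium alkoxide 26 (not isolated)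
Conditions: Me3Al (1.0 equiv), toluene, −78 → −20 °C; then 25 (1.5 equiv), −20 → 23 °C; aq potassium sodium tartrate
Reagents that add atoms: none
Why: Me3Al converts the tertiary C8 hydroxyl of 22 into a dimethylaluminium alkoxide whose Lewis-acidic metal binds the formyl oxygen of 25, so that a normal-demand [4+2] cycloaddition between the 2-silyloxy diene and the enal runs inside a self-assembled complex; the closest known reaction type is the Lewis-acid-tethered Diels–Alder reaction of dienols through magnesium or aluminium alkoxides, combined with the usual cycloaddition of 2-silyloxy dienes with 2-substituted enals. One ring is closed, the cyclohexene C1–C14–C13–C12–C11–C10, by concerted [4+2] formation of C13–C14 and C1–C10, while the chelate ring through aluminium is temporary and is opened by the work-up. The regiochemistry follows from the polarisation of both partners, the nucleophilic C13 terminus of the enol ether bonding to C14 (the β-carbon of the enal) and C10 to C1. With H9 held in the diene plane by allylic strain against the C11 methyl, the tether brings the dienophile to the diene face that carries C8 and away from the C9 acetate, so the D-erythrulose-derived C9 centre controls C10 (S), and the tethered formyl group is held exo, which puts it trans to C9 and the methyl cis and so controls C1 (R). The Z geometry of 25 keeps the butanoyloxy group on the side of the formyl group and thereby controls C14 (S), and the tetrasubstituted enol ether that remains stores the C12 ketone and lets C11 be set later. The step needs facial and exo selectivity that an untethered reaction would not give, and conjugate (1,4) rather than carbonyl (1,2, Mukaiyama aldol) attack; the alkoxide tether, its only mild Lewis acidity and the matched polarisation of diene and dienophile are what should secure them.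

Step 18
Reactants: 27 cycloadduct
Product: 28 macrocyclic C2 alcohol
Conditions: CrCl2 (10 equiv), NiCl2 (0.1 equiv), DMSO/THF (3:1), 0.002 M, 23 °C; aq NH4Cl
Reagents that add atoms: none
Why: Nozaki–Hiyama–Kishi reaction in which the dienyl iodide becomes a dienylchromium species that adds to the neopentyl aldehyde (free in equilibrium with any C2–O8 hemiacetal) beside the esters and the enol ether, with retention of the E geometry and closure of the ten-membered ring at high dilution, the C2 carbinol being expected from attack on the outward face of the formyl group in the trans-fused ring system.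

Step 19
Reactants: 28 macrocyclic C2 alcohol
Product: 29 C2,C9 diacetate
Conditions: Ac2O, DMAP, pyridine, 23 °C
Reagents that add atoms: acetic anhydride, CC(=O)OC(C)=O
Why: DMAP-catalysed acetylation of the secondary dienylic C2 hydroxyl, the tertiary C8 hydroxyl being left untouched.

Step 20
Reactants: 29 C2,C9 diacetate
Product: 30 C6 alcohol with C12 ketone
Conditions: HF·pyridine, pyridine, THF, 0 → 23 °C; aq NaHCO3
Reagents that add atoms: none
Why: Fluoride cleaves both silicon–oxygen bonds and the liberated enol is protonated at C11 from the α-face, anti to the C15 methyl and the C9-bearing bond, which places the C20 methyl β as in the target (kinetic protonation).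

Step 21
Reactants: 30 C6 alcohol with C12 ketone
Product: 31 CNP0283653.2 (target)
Conditions: PPh3, hexachloroacetone, CH2Cl2, −20 → 0 °C
Reagents that add atoms: hexachloroacetone, ClC(Cl)(Cl)C(=O)C(Cl)(Cl)Cl
Why: Appel-type chlorination converts the secondary allylic alcohol into the chloride by SN2 displacement with inversion at C6 and with little allylic transposition under these neutral conditions, the hindered tertiary C8 hydroxyl and the β-acyloxy ketone being inert.

**Compound list**

1 | D-erythrulose, (3R)-1,3,4-trihydroxybutan-2-one | OC[C@@H](O)C(=O)CO | starting material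
2 | 3,4-O-isopropylidene-D-erythrulose, 1-[(4R)-2,2-dimethyl-1,3-dioxolan-4-yl]-2-hydroxyethan-1-one (C7–OH, C8 ketone, C9/C10 acetonide) | CC1(C)OC[C@@H](O1)C(=O)CO | intermediate
3 | 1-O-triethylsilyl ether of 2 | CC1(C)OC[C@@H](O1)C(=O)CO[Si](CC)(CC)CC | intermediate
4 | acrolein (prop-2-enal) | C=CC=O | starting material
5 | 2,3-dibromopropanal (racemic) | BrCC(Br)C=O | intermediate (not isolated)
6 | 2-bromoacrolein (2-bromoprop-2-enal) | C=C(Br)C=O | intermediate
7 | dicyclohexylboron Z-enolate of 3 (C7=C8, boron on the C8 oxygen, cis to the C7 silyloxy group) | CC1(C)OC[C@@H](O1)/C(OB(C2CCCCC2)C2CCCCC2)=C/O[Si](CC)(CC)CC | intermediate (not isolated)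
8 | syn,syn-aldol, (2S,3S)-4-bromo-1-[(4R)-2,2-dimethyl-1,3-dioxolan-4-yl]-3-hydroxy-2-(triethylsilyloxy)pent-4-en-1-one (C6–OH and C7–OSi syn, C7–O and C9–O syn) | CC1(C)OC[C@@H](O1)C(=O)[C@@H](O[Si](CC)(CC)CC)[C@H](O)C(Br)=C | intermediate
9 | C6 tert-butyldimethylsilyl ether of 8 | CC1(C)OC[C@@H](O1)C(=O)[C@@H](O[Si](CC)(CC)CC)[C@H](O[Si](C)(C)C(C)(C)C)C(Br)=C | intermediate
10 | α-hydroxy ketone, 9 without the triethylsilyl group (C7–OH free) | CC1(C)OC[C@@H](O1)C(=O)[C@@H](O)[C@H](O[Si](C)(C)C(C)(C)C)C(Br)=C | intermediate
11 | 2-bromopropanoyl bromide (racemic) | CC(Br)C(Br)=O | starting material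
12 | C7 2-bromopropanoate of 10 (both epimers at the CHBr carbon) | CC1(C)OC[C@@H](O1)C(=O)[C@@H](OC(=O)C(C)Br)[C@H](O[Si](C)(C)C(C)(C)C)C(Br)=C | intermediate
13 | hydroxy lactone: γ-lactone C19(=O)–O–C7, tertiary C8–OH cis to the C17 methyl and to the C7 arm CH(OSiMe2t-Bu)–C(Br)=CH2, (4R)-dioxolanyl group (C9/C10) on C8 | CC1(C)OC[C@@H](O1)[C@]2(O)[C@@H](C)C(=O)O[C@H]2[C@H](O[Si](C)(C)C(C)(C)C)C(Br)=C | intermediate
14 | (E)-1,2-bis(tributylstannyl)ethene | CCCC[Sn](CCCC)(CCCC)/C=C/[Sn](CCCC)(CCCC)CCCC | starting material
15 | (E)-dienylstannane: 13 with (E)-CH=CH–SnBu3 on C5 in place of bromine | CC1(C)OC[C@@H](O1)[C@]2(O)[C@@H](C)C(=O)O[C@H]2[C@H](O[Si](C)(C)C(C)(C)C)C(=C)/C=C/[Sn](CCCC)(CCCC)CCCC | intermediate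
16 | (E)-dienyl iodide: 15 with iodine on C3 in place of tin | CC1(C)OC[C@@H](O1)[C@]2(O)[C@@H](C)C(=O)O[C@H]2[C@H](O[Si](C)(C)C(C)(C)C)C(=C)/C=C/I | intermediate
17 | triol: 16 without the acetonide (C8, C9, C10 hydroxyls) | OC[C@@H](O)[C@]1(O)[C@@H](C)C(=O)O[C@H]1[C@H](O[Si](C)(C)C(C)(C)C)C(=C)/C=C/I | intermediate
18 | α-hydroxy aldehyde: 17 with C10 as aldehyde | O=C[C@@H](O)[C@]1(O)[C@@H](C)C(=O)O[C@H]1[C@H](O[Si](C)(C)C(C)(C)C)C(=C)/C=C/I | intermediate
19 | 3-(triphenyl-λ5-phosphanylidene)butan-2-one | CC(=O)C(C)=P(c1ccccc1)(c1ccccc1)c1ccccc1 | starting material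
20 | (E)-enone: C13H3–C12(=O)–C11(CH3)=C10H–C9H(OH)–lactone arm | CC(=O)/C(C)=C/[C@@H](O)[C@]1(O)[C@@H](C)C(=O)O[C@H]1[C@H](O[Si](C)(C)C(C)(C)C)C(=C)/C=C/I | intermediate
21 | C9 acetate of 20 | CC(=O)/C(C)=C/[C@@H](OC(C)=O)[C@]1(O)[C@@H](C)C(=O)O[C@H]1[C@H](O[Si](C)(C)C(C)(C)C)C(=C)/C=C/I | intermediate
22 | 2-silyloxy diene: triisopropylsilyl dienol ether of 21 (C13H2=C12(OSi)–C11(CH3)=C10H, E) | C=C(O[Si](C(C)C)(C(C)C)C(C)C)/C(C)=C/[C@@H](OC(C)=O)[C@]1(O)[C@@H](C)C(=O)O[C@H]1[C@H](O[Si](C)(C)C(C)(C)C)C(=C)/C=C/I | intermediate
23 | 2-methylmalonaldehyde (2-methylpropanedial, enol form 3-hydroxy-2-methylprop-2-enal) | CC(C=O)C=O | starting material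
24 | lithium Z-enolate of 23 (chelate, O– cis to the formyl group) | [Li+].[O-]/C=C(\C=O)C | intermediate (not isolated)
25 | (Z)-3-(butanoyloxy)-2-methylprop-2-enal | CCCC(=O)O/C=C(\C=O)C | intermediate
26 | dimethylaluminium alkoxide of 22 (aluminium on the C8 oxygen) | C=C(O[Si](C(C)C)(C(C)C)C(C)C)/C(C)=C/[C@@H](OC(C)=O)[C@]1(O[Al](C)C)[C@@H](C)C(=O)O[C@H]1[C@H](O[Si](C)(C)C(C)(C)C)C(=C)/C=C/I | intermediate (not isolated)
27 | cycloadduct: cyclohexene with C1 (R; methyl and formyl C2), C14 (S; butanoyloxy), C11=C12 triisopropylsilyl enol ether, C10 (S) bearing the C9-acetoxy lactone arm with C6–OSiMe2t-Bu and the (E)-dienyl iodide | O=C[C@@]1(C)[C@@H](OC(=O)CCC)CC(O[Si](C(C)C)(C(C)C)C(C)C)=C(C)[C@@H]1[C@@H](OC(C)=O)[C@]2(O)[C@@H](C)C(=O)O[C@H]2[C@H](O[Si](C)(C)C(C)(C)C)C(=C)/C=C/I | intermediate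
28 | macrocyclic C2 alcohol: briarane ring system with C2–OH, C9–OAc, C8–OH, C6–OSiMe2t-Bu, C11=C12 triisopropylsilyl enol ether, C14 butanoate, (3E)-diene with C16 methylene | C=C1/C=C/[C@@H](O)[C@]2(C)[C@@H]([C@@H](OC(C)=O)[C@]3(O)[C@@H](C)C(=O)O[C@H]3[C@@H]1O[Si](C)(C)C(C)(C)C)C(C)=C(O[Si](C(C)C)(C(C)C)C(C)C)C[C@@H]2OC(=O)CCC | intermediate
29 | C2,C9 diacetate: C2 acetate of 28 | C=C1/C=C/[C@@H](OC(C)=O)[C@]2(C)[C@@H]([C@@H](OC(C)=O)[C@]3(O)[C@@H](C)C(=O)O[C@H]3[C@@H]1O[Si](C)(C)C(C)(C)C)C(C)=C(O[Si](C(C)C)(C(C)C)C(C)C)C[C@@H]2OC(=O)CCC | intermediate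
30 | C6 alcohol: target with OH of inverted configuration (6R) in place of chlorine; C12 ketone, (11R) methyl | C=C1/C=C/[C@@H](OC(C)=O)[C@]2(C)[C@@H]([C@@H](OC(C)=O)[C@]3(O)[C@@H](C)C(=O)O[C@H]3[C@@H]1O)[C@@H](C)C(=O)C[C@@H]2OC(=O)CCC | intermediate
31 | CNP0283653.2, (1R,2R,3E,6S,7R,8R,9R,10S,11R,14S,17R)-2,9-diacetoxy-14-butanoyloxy-6-chloro-8-hydroxy-12-oxobriara-3,5(16)-dien-19,7-olide | C=C1/C=C/[C@@H](OC(C)=O)[C@]2(C)[C@@H]([C@@H](OC(C)=O)[C@]3(O)[C@@H](C)C(=O)O[C@H]3[C@H]1Cl)[C@@H](C)C(=O)C[C@@H]2OC(=O)CCC | target

**Totals.** Total step count: 21. Longest linear sequence: 19 steps (steps 1, 2, 4–15 and 17–21, from D-erythrulose).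

**Steps most likely to fail**

Step 17 (tethered Diels–Alder). What may go wrong is carbonyl (1,2) attack of the enol ether on the aluminium-bound aldehyde, transfer of the butanoyl group from the activated enol ester to the alkoxide, or cycloaddition outside the tether with the opposite facial and endo/exo sense. Fallback: the order of the two ring-forming events is reversed so that the carbon chain itself is the tether. It sets out from 21 and 25. An intermolecular Nozaki–Hiyama–Kishi coupling (CrCl2, NiCl2 cat., DMSO, 23 °C) of the dienyl iodide of 21 with the aldehyde of 25 should give the allylic alcohol F1 (both C2 epimers), which is oxidised without delay (DMP, NaHCO3, CH2Cl2) to the cross-conjugated dienone F2. Enol silylation (i-Pr3SiOTf, Et3N, CH2Cl2) gives the silyloxy diene F3. Heating at high dilution (toluene, 0.001 M, 110 °C, BHT) should bring about an intramolecular Diels–Alder reaction of the C2-keto-activated C1=C14 enol ester with the diene; this again forms C13–C14 and C1–C10 in one operation and closes the six- and ten-membered rings together to the macrocyclic ketone F4. Luche reduction (NaBH4, CeCl3·7H2O, MeOH/THF, −78 °C) of the C2 ketone then comes back to the route at 28.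

Step 18 (macrocyclic Nozaki–Hiyama–Kishi closure). What may go wrong is oligomerisation in place of ring closure, reduction of the dienyl iodide without C–C bond formation, or addition to the wrong face of the aldehyde. Fallback: the bond is made through boron and rhodium. It sets out from 27. Miyaura borylation (bis(pinacolato)diboron, PdCl2(dppf), KOAc, dioxane, 80 °C) should give the dienyl pinacol boronate F5. An intramolecular rhodium-catalysed 1,2-addition of the alkenyl boronate to the aldehyde ([Rh(cod)OH]2, BINAP, dioxane/H2O, 40 °C, high dilution) then closes the ring and comes back at 28; the chiral ligand adds reagent control at C2.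

Step 8 (samarium Reformatsky lactonisation). What may go wrong is reductive cleavage of the α-acyloxy ketone C–O bond in place of ring closure, or closure to the wrong C8 epimer. Fallback: the propionate unit is added between molecules under chelation control. It sets out from 9. A Reformatsky reaction (ethyl 2-bromopropanoate, activated Zn, THF, 0 °C, zinc chelated by the ketone and the dioxolane oxygen) should give the β-hydroxy ester F6. HF·pyridine (pyridine, THF, 0 °C) then frees the C7 hydroxyl, which lactonises (pyridinium tosylate, toluene, 60 °C, then DBU to equilibrate C17), and the route is rejoined at 13.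

**Further compounds**

F1 | step 17 | allylic alcohol: 21 joined at C3 to C2 of 25, C2–OH (both epimers), C1=C14 enol butanoate (Z) | CC(=O)/C(C)=C/[C@@H](OC(C)=O)[C@]1(O)[C@@H](C)C(=O)O[C@H]1[C@H](O[Si](C)(C)C(C)(C)C)C(=C)/C=C/C(O)/C(C)=C\OC(=O)CCC
F2 | step 17 | cross-conjugated dienone: C2 ketone of F1 | CC(=O)/C(C)=C/[C@@H](OC(C)=O)[C@]1(O)[C@@H](C)C(=O)O[C@H]1[C@H](O[Si](C)(C)C(C)(C)C)C(=C)/C=C/C(=O)/C(C)=C\OC(=O)CCC
F3 | step 17 | silyloxy diene: triisopropylsilyl dienol ether of F2 at C12 | C=C(O[Si](C(C)C)(C(C)C)C(C)C)/C(C)=C/[C@@H](OC(C)=O)[C@]1(O)[C@@H](C)C(=O)O[C@H]1[C@H](O[Si](C)(C)C(C)(C)C)C(=C)/C=C/C(=O)/C(C)=C\OC(=O)CCC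
F4 | step 17 | macrocyclic ketone: 28 with C2 as ketone | C=C1/C=C/C(=O)[C@]2(C)[C@@H]([C@@H](OC(C)=O)[C@]3(O)[C@@H](C)C(=O)O[C@H]3[C@@H]1O[Si](C)(C)C(C)(C)C)C(C)=C(O[Si](C(C)C)(C(C)C)C(C)C)C[C@@H]2OC(=O)CCC
F5 | step 18 | dienyl pinacol boronate: 27 with the pinacolboryl group on C3 in place of iodine | O=C[C@@]1(C)[C@@H](OC(=O)CCC)CC(O[Si](C(C)C)(C(C)C)C(C)C)=C(C)[C@@H]1[C@@H](OC(C)=O)[C@]2(O)[C@@H](C)C(=O)O[C@H]2[C@H](O[Si](C)(C)C(C)(C)C)C(=C)/C=C/B3OC(C)(C)C(C)(C)O3
F6 | step 8 | β-hydroxy ester: 9 with C8 as tertiary alcohol bearing CH(CH3)CO2Et (C17 epimers) | CC1(C)OC[C@@H](O1)[C@](O)(C(C)C(=O)OCC)[C@@H](O[Si](CC)(CC)CC)[C@H](O[Si](C)(C)C(C)(C)C)C(Br)=C
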